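**Retrosynthetic overview** (naphthalene numbering: C1 carries the aryl group, C2/C3 the methyls, C6 the OH, C7 the OMe)
1. Target 11 ⇐ benzyl ether 10 by O‑debenzylation (last step).
2. Ring B of 10 ⇐ γ‑hydroxy aryl ketone 9: the C1–C8a bond forms by attack of ring A (para to OBn) on the ketone, and loss of two H2O aromatises ring B without an oxidant.
3. 9 ⇐ γ‑butyrolactone 5 + 3,4,5‑trimethoxyphenyllithium 7 (C1–aryl bond, single addition).
4. 5 ⇐ key step: the C3–C4 bond joins the β‑carbon of tiglic aldehyde 1, made nucleophilic as the carbene‑bound homoenolate 3, to the carbonyl carbon of aldehyde 2.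
5. Ring order: temporary γ‑lactone first, carbocyclic ring B second; ring A and the pendant aryl ring are bought.

Assumption: the target has no stereocentre and no stereogenic axis (the pendant ring is symmetric), so the "single enantiomer" is the one achiral compound. Intermediates 4, 5, 8 and 9 are used as racemic diastereomer mixtures because all their stereocentres are erased in step 2.

**Step 1**
Reactants: 1 (E)‑2‑methylbut‑2‑enal (tiglic aldehyde); 2 3‑(benzyloxy)‑4‑methoxybenzaldehyde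
Product: 5 5‑[3‑(benzyloxy)‑4‑methoxyphenyl]‑3,4‑dimethyloxolan‑2‑one (racemic diastereomer mixture), via Breslow homoenolate 3 (not isolated), via acyl azolium alkoxide 4 (not isolated)
Conditions: 1,3‑bis(2,4,6‑trimethylphenyl)imidazolium chloride (IMes·HCl, 10 mol%), DBU (20 mol%), THF/t‑BuOH 10:1, 40 °C; 2 (1.5 equiv), 1 added over 8 h
Reagents that add atoms: none
Why: Proposed new method: the free carbene adds to 1 and the resulting Breslow intermediate 3 is a homoenolate whose β‑carbon, normally electrophilic, attacks the electrophilic carbonyl carbon of 2; tautomerisation to acyl azolium 4 and intramolecular O‑acylation close the lactone and release the carbene, so all atoms of 1 and 2 end up in 5; the closest known reaction is the NHC‑catalysed homoenolate annulation of β‑substituted enals with aryl aldehydes to γ‑butyrolactones, stretched here to an α‑methyl enal (slower Breslow formation, but its hindered carbonyl also suppresses enal self‑annulation) and an electron‑rich aldehyde; the three stereocentres form without control, which does not matter.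

**Step 2**
Reactants: 5 5‑[3‑(benzyloxy)‑4‑methoxyphenyl]‑3,4‑dimethyloxolan‑2‑one; 6 5‑bromo‑1,2,3‑trimethoxybenzene
Product: 10 6‑(benzyloxy)‑7‑methoxy‑2,3‑dimethyl‑1‑(3,4,5‑trimethoxyphenyl)naphthalene, via 3,4,5‑trimethoxyphenyllithium 7 (not isolated), via lithium lactolate 8 (not isolated), via hydroxy ketone 9 (not isolated)
Conditions: 6 (1.15 equiv), n‑BuLi (1.1 equiv), THF, −78 °C; add 5, −78 °C, 1 h; then TFA (20 equiv), CH2Cl2, −78 °C → 40 °C
Reagents that add atoms: none
Why: Bromine–lithium exchange gives 7, which adds once to the lactone because the tetrahedral lactolate 8 survives at −78 °C; acid then frees γ‑hydroxy ketone 9, whose ring A attacks the protonated aryl ketone at the position para to OBn (Bradsher‑type Friedel–Crafts cyclodehydration), and loss of two molecules of water aromatises ring B and removes every stereocentre.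

**Step 3**
Reactants: 10 6‑(benzyloxy)‑7‑methoxy‑2,3‑dimethyl‑1‑(3,4,5‑trimethoxyphenyl)naphthalene
Product: 11 3‑methoxy‑6,7‑dimethyl‑5‑(3,4,5‑trimethoxyphenyl)naphthalen‑2‑ol (target)
Conditions: H2 (1 atm), 10% Pd/C, EtOAc/MeOH 1:1, rt
Reagents that add atoms: none
Why: Catalytic hydrogenolysis cleaves the benzylic C–O bond of the aryl benzyl ether, while the methyl ethers and the naphthalene core are inert at 1 atm and room temperature; no stereocentre is involved.

**Compound list**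
1 | (E)‑2‑methylbut‑2‑enal (tiglic aldehyde) | C/C=C(\C)C=O | starting material
2 | 3‑(benzyloxy)‑4‑methoxybenzaldehyde (O‑benzylisovanillin) | COc1ccc(C=O)cc1OCc1ccccc1 | starting material
3 | Breslow homoenolate, 2‑[(E)‑1‑hydroxy‑2‑methylbut‑2‑en‑1‑ylidene]‑1,3‑bis(2,4,6‑trimethylphenyl)‑2,3‑dihydro‑1H‑imidazole | C/C=C(\C)C(O)=C1N(c2c(C)cc(C)cc2C)C=CN1c1c(C)cc(C)cc1C | intermediate (not isolated)
4 | acyl azolium alkoxide, 2‑{4‑[3‑(benzyloxy)‑4‑methoxyphenyl]‑2,3‑dimethyl‑4‑oxidobutanoyl}‑1,3‑bis(2,4,6‑trimethylphenyl)imidazolium zwitterion (diastereomer mixture, racemic) | COc1ccc(cc1OCc1ccccc1)C([O-])C(C)C(C)C(=O)c1n(-c2c(C)cc(C)cc2C)cc[n+]1-c1c(C)cc(C)cc1C | intermediate (not isolated)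
5 | 5‑[3‑(benzyloxy)‑4‑methoxyphenyl]‑3,4‑dimethyloxolan‑2‑one (diastereomer mixture, racemic; no stereodescriptors on purpose) | COc1ccc(cc1OCc1ccccc1)C1OC(=O)C(C)C1C | intermediate
6 | 5‑bromo‑1,2,3‑trimethoxybenzene | COc1cc(Br)cc(OC)c1OC | starting material
7 | 3,4,5‑trimethoxyphenyllithium | [Li]c1cc(OC)c(OC)c(OC)c1 | intermediate (not isolated)
8 | lithium 5‑[3‑(benzyloxy)‑4‑methoxyphenyl]‑3,4‑dimethyl‑2‑(3,4,5‑trimethoxyphenyl)oxolan‑2‑olate (diastereomer mixture, racemic) | [Li]OC1(c2cc(OC)c(OC)c(OC)c2)OC(c2ccc(OC)c(OCc3ccccc3)c2)C(C)C1C | intermediate (not isolated)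
9 | 4‑[3‑(benzyloxy)‑4‑methoxyphenyl]‑4‑hydroxy‑2,3‑dimethyl‑1‑(3,4,5‑trimethoxyphenyl)butan‑1‑one (in equilibrium with its cyclic lactol; diastereomer mixture, racemic) | COc1ccc(cc1OCc1ccccc1)C(O)C(C)C(C)C(=O)c1cc(OC)c(OC)c(OC)c1 | intermediate (not isolated)
10 | 6‑(benzyloxy)‑7‑methoxy‑2,3‑dimethyl‑1‑(3,4,5‑trimethoxyphenyl)naphthalene (achiral) | COc1cc2c(-c3cc(OC)c(OC)c(OC)c3)c(C)c(C)cc2cc1OCc1ccccc1 | intermediate
11 | 3‑methoxy‑6,7‑dimethyl‑5‑(3,4,5‑trimethoxyphenyl)naphthalen‑2‑ol (achiral) | COc1cc2c(-c3cc(OC)c(OC)c(OC)c3)c(C)c(C)cc2cc1O | target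

**Totals**
Total step count: 3. Longest linear sequence: 3 steps (1 + 2 → 5 → 10 → 11).

**Steps most likely to fail, with fallbacks**

Step 1 (highest risk). The α‑methyl group of 1 slows Breslow formation, and the electron‑rich aldehyde 2 is a weak acceptor, so benzoin formation from 2 or recovery of starting materials may win. The fallback sets out from 2 and returns at 5, making the same C3–C4 bond with a stoichiometric ester homoenolate. Purchased ethyl tiglate (ethyl (E)‑2‑methylbut‑2‑enoate, C/C=C(\C)C(=O)OCC) takes up HBr (33% HBr in AcOH, rt) at the β‑carbon to give ethyl 3‑bromo‑2‑methylbutanoate F1. Zinc dust with LiCl in THF at 40 °C inserts into the C–Br bond to give (4‑ethoxy‑3‑methyl‑4‑oxobutan‑2‑yl)zinc bromide F2. F2 adds to 2 in the presence of Me3SiCl (THF/N,N‑dimethylacetamide, 0 °C → rt) to give ethyl 4‑[3‑(benzyloxy)‑4‑methoxyphenyl]‑2,3‑dimethyl‑4‑[(trimethylsilyl)oxy]butanoate F3. Aqueous 1 M HCl in THF at 40 °C removes the silyl group to give ethyl 4‑[3‑(benzyloxy)‑4‑methoxyphenyl]‑4‑hydroxy‑2,3‑dimethylbutanoate F4, which lactonises in the same flask to 5.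

Step 2 (second). Risks are enolisation or double addition at the lactone, and capture of the C4 benzylic cation by the trimethoxyphenyl ring instead of ring A attacking the ketone. The ketone deactivates that ring, which is why the intended path should win, but it is not guaranteed. If THF merely buffers the acid, the volatiles are stripped and the residue is taken up in TFA/CH2Cl2 before resorting to the fallback. The fallback sets out from 5 and returns at 10, closing ring B by acylation before the aryl group is introduced. Ionic hydrogenolysis of the benzylic lactone C–O bond (Et3SiH, TFA, CH2Cl2, 0 °C → rt) gives 4‑[3‑(benzyloxy)‑4‑methoxyphenyl]‑2,3‑dimethylbutanoic acid F5. Intramolecular Friedel–Crafts acylation para to OBn (TFAA, CH2Cl2, 0 °C → rt) gives 6‑(benzyloxy)‑7‑methoxy‑2,3‑dimethyl‑3,4‑dihydronaphthalen‑1(2H)‑one F6. Addition of 7 (made from 6 and n‑BuLi as before; THF, −78 °C) and quenching with TsOH·H2O gives 6‑(benzyloxy)‑7‑methoxy‑2,3‑dimethyl‑1‑(3,4,5‑trimethoxyphenyl)‑1,2,3,4‑tetrahydronaphthalen‑1‑ol F7. Warming in toluene at 80 °C with the same acid dehydrates it to 7‑(benzyloxy)‑6‑methoxy‑2,3‑dimethyl‑4‑(3,4,5‑trimethoxyphenyl)‑1,2‑dihydronaphthalene F8. Dehydrogenation with DDQ (toluene, 80 °C) gives 10.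

Step 3 (lowest risk). Hydrogenolysis of the hindered, poorly soluble naphthyl ether could be sluggish or accompanied by partial ring reduction. The fallback sets out from 5 and returns at 11, removing the benzyl group before the naphthalene exists. Hydrogenolysis of 5 under neutral conditions (H2 1 atm, 10% Pd/C, EtOAc, rt, stopped after one equivalent) gives 5‑(3‑hydroxy‑4‑methoxyphenyl)‑3,4‑dimethyloxolan‑2‑one F9. Treatment with 7 (2.2 equiv, THF, −78 °C; the first equivalent is spent on the phenol) followed by TFA/CH2Cl2 gives 4‑hydroxy‑4‑(3‑hydroxy‑4‑methoxyphenyl)‑2,3‑dimethyl‑1‑(3,4,5‑trimethoxyphenyl)butan‑1‑one F10. F10 cyclodehydrates in the same flask, para to the free OH, directly to 11.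

**Further compounds**
F1 | step 1 | ethyl 3‑bromo‑2‑methylbutanoate | CCOC(=O)C(C)C(C)Br
F2 | step 1 | (4‑ethoxy‑3‑methyl‑4‑oxobutan‑2‑yl)zinc bromide | CCOC(=O)C(C)C(C)[Zn]Br
F3 | step 1 | ethyl 4‑[3‑(benzyloxy)‑4‑methoxyphenyl]‑2,3‑dimethyl‑4‑[(trimethylsilyl)oxy]butanoate | CCOC(=O)C(C)C(C)C(O[Si](C)(C)C)c1ccc(OC)c(OCc2ccccc2)c1
F4 | step 1 | ethyl 4‑[3‑(benzyloxy)‑4‑methoxyphenyl]‑4‑hydroxy‑2,3‑dimethylbutanoate | CCOC(=O)C(C)C(C)C(O)c1ccc(OC)c(OCc2ccccc2)c1
F5 | step 2 | 4‑[3‑(benzyloxy)‑4‑methoxyphenyl]‑2,3‑dimethylbutanoic acid | COc1ccc(cc1OCc1ccccc1)CC(C)C(C)C(=O)O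
F6 | step 2 | 6‑(benzyloxy)‑7‑methoxy‑2,3‑dimethyl‑3,4‑dihydronaphthalen‑1(2H)‑one | COc1cc2c(cc1OCc1ccccc1)CC(C)C(C)C2=O
F7 | step 2 | 6‑(benzyloxy)‑7‑methoxy‑2,3‑dimethyl‑1‑(3,4,5‑trimethoxyphenyl)‑1,2,3,4‑tetrahydronaphthalen‑1‑ol | COc1cc2c(cc1OCc1ccccc1)CC(C)C(C)C2(O)c1cc(OC)c(OC)c(OC)c1
F8 | step 2 | 7‑(benzyloxy)‑6‑methoxy‑2,3‑dimethyl‑4‑(3,4,5‑trimethoxyphenyl)‑1,2‑dihydronaphthalene | COc1cc2c(cc1OCc1ccccc1)CC(C)C(C)=C2c1cc(OC)c(OC)c(OC)c1
F9 | step 3 | 5‑(3‑hydroxy‑4‑methoxyphenyl)‑3,4‑dimethyloxolan‑2‑one | COc1ccc(cc1O)C1OC(=O)C(C)C1C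
F10 | step 3 | 4‑hydroxy‑4‑(3‑hydroxy‑4‑methoxyphenyl)‑2,3‑dimethyl‑1‑(3,4,5‑trimethoxyphenyl)butan‑1‑one | COc1ccc(cc1O)C(O)C(C)C(C)C(=O)c1cc(OC)c(OC)c(OC)c1
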